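Ring B is read as a Hagemann-ester-type cyclohexenone (labdane numbering). With C6 as a ketone, its neighbours C5 and C7 are nucleophilic, while C10 and C8 are the β-carbon and the acetyl carbon of an alkylidene acetoacetate whose ester carbon becomes C11. One amine-mediated Michael–aldol condensation of an acyclic keto alkylidene acetoacetate thus closes ring A (C5–C10, creating the quaternary C10 and C5) and ring B (C7–C8) together. It is steered by the C2 and C4 stereocentres, which stem from (R)-epichlorohydrin and a lactone alkylation. The C11 ester then places the C8=C9 alkene and carries the furan, later butenolide, side chain.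

Key step: step 9

Remark: the SMILES is read as 6α-acetoxy-2α,19-dihydroxylabda-8,13-dien-15,16-olide (2R,4S,5R,6S,10S; trans-decalin, 10β-CH3, 5α-H, equatorial 2α-OH and 6α-OAc, axial C19); labdane numbering is used for all later compounds.

Step 1
Reactants: 1 (R)-epichlorohydrin; 2 isopropenylmagnesium bromide
Product: 4 (R)-2-(2-methylprop-2-en-1-yl)oxirane, via (R)-1-chloro-4-methylpent-4-en-2-ol 3 (not isolated)
Conditions: CuI (10 mol %), THF, −40 °C; then NaOH, H2O/Et2O, rt
Reagents that add atoms: none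
Why: Copper-catalysed Grignard opening of the epoxide at its CH2 terminus followed by base-induced closure of the chlorohydrin should give the homologous epoxide with the carbinol centre (future C2) untouched.

Step 2
Reactants: 4 (R)-2-(2-methylprop-2-en-1-yl)oxirane; 5 propionic acid
Product: 7 (5S)-3-methyl-5-(2-methylprop-2-en-1-yl)oxolan-2-one, via (4S)-4-hydroxy-2,6-dimethylhept-6-enoic acid 6 (not isolated)
Conditions: LiN(iPr)2 (2.2 equiv), THF/DMPU, 0 → 45 °C; aq. HCl; TsOH (cat.), toluene, rt
Reagents that add atoms: none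
Why: The carboxylic acid dianion should open the terminal epoxide at CH2 (enolate alkylation by an epoxide) and the γ-hydroxy acid should lactonise, the uncontrolled α-methyl centre being erased in step 3.

Step 3
Reactants: 7 (5S)-3-methyl-5-(2-methylprop-2-en-1-yl)oxolan-2-one; 8 propargyl bromide
Product: 9 (3R,5R)-3-methyl-5-(2-methylprop-2-en-1-yl)-3-(prop-2-yn-1-yl)oxolan-2-one
Conditions: LiN(iPr)2, THF/DMPU, −78 °C; then 8, −78 → −30 °C
Reagents that add atoms: none
Why: Alkylation of the planar lactone enolate should occur anti to the C5 substituent (1,3-induction), so the propargyl group (future C5–C7) enters trans to the 2-methylallyl arm and the quaternary centre (future C4) gets the relative configuration of the target.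

Step 4
Reactants: 9 (3R,5R)-3-methyl-5-(2-methylprop-2-en-1-yl)-3-(prop-2-yn-1-yl)oxolan-2-one
Product: 10 (2R,4R)-2,6-dimethyl-2-(prop-2-yn-1-yl)hept-6-ene-1,4-diol
Conditions: LiAlH4, THF, 0 °C → rt
Reagents that add atoms: none
Why: Hydride reduction of the lactone should give the 1,4-diol (future C19 and C2 hydroxyls) without touching alkene, alkyne or stereocentres.

Step 5
Reactants: 10 (2R,4R)-2,6-dimethyl-2-(prop-2-yn-1-yl)hept-6-ene-1,4-diol
Product: 11 (2R,4R)-1,4-bis(tert-butyldimethylsilyloxy)-2,6-dimethyl-2-(prop-2-yn-1-yl)hept-6-ene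
Conditions: TBSOTf, 2,6-lutidine, CH2Cl2, 0 °C
Reagents that add atoms: tert-butyldimethylsilyl trifluoromethanesulfonate, CC(C)(C)[Si](C)(C)OS(=O)(=O)C(F)(F)F
Why: Silylation with the silyl triflate should protect both the secondary and the neopentyl primary hydroxyl as TBS ethers, which should last until the final fluoride cleavage.

Step 6
Reactants: 11 (2R,4R)-1,4-bis(tert-butyldimethylsilyloxy)-2,6-dimethyl-2-(prop-2-yn-1-yl)hept-6-ene
Product: 12 (4S,6R)-4-(tert-butyldimethylsilyloxy)-6-[(tert-butyldimethylsilyloxy)methyl]-6-methylnon-8-yn-2-one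
Conditions: O3, CH2Cl2/MeOH, −78 °C; then Me2S, −78 °C → rt
Reagents that add atoms: ozone, [O-][O+]=O
Why: Ozonolysis with reductive work-up should cleave the 1,1-disubstituted alkene, which reacts far faster with ozone than the terminal alkyne, to give the C10 methyl ketone.

Step 7
Reactants: 12 (4S,6R)-4-(tert-butyldimethylsilyloxy)-6-[(tert-butyldimethylsilyloxy)methyl]-6-methylnon-8-yn-2-one; 13 methyl acetoacetate
Product: 14 methyl (5R,7R)-2-acetyl-5-(tert-butyldimethylsilyloxy)-7-[(tert-butyldimethylsilyloxy)methyl]-3,7-dimethyldec-2-en-9-ynoate (E/Z mixture)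
Conditions: TiCl4, pyridine, THF, 0 °C → rt
Reagents that add atoms: none
Why: TiCl4/pyridine-mediated Knoevenagel condensation of the methyl ketone with the β-keto ester should give the tetrasubstituted alkylidene acetoacetate, whose alkene geometry is of no consequence because C9 loses it in step 9.

Step 8
Reactants: 14 methyl (5R,7R)-2-acetyl-5-(tert-butyldimethylsilyloxy)-7-[(tert-butyldimethylsilyloxy)methyl]-3,7-dimethyldec-2-en-9-ynoate
Product: 15 methyl (5R,7S)-2-acetyl-5-(tert-butyldimethylsilyloxy)-7-[(tert-butyldimethylsilyloxy)methyl]-3,7-dimethyl-9-oxodec-2-enoate (E/Z mixture)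
Conditions: Ph3PAuCl (2 mol %), AgOTf (2 mol %), H2O, 1,4-dioxane, 60 °C
Reagents that add atoms: water, O
Why: Gold-catalysed Markovnikov hydration of the terminal alkyne should unmask the C6 methyl ketone, which was kept latent so that only the C10 ketone could condense in step 7.

Step 9
Reactants: 15 methyl (5R,7S)-2-acetyl-5-(tert-butyldimethylsilyloxy)-7-[(tert-butyldimethylsilyloxy)methyl]-3,7-dimethyl-9-oxodec-2-enoate
Product: 18 methyl 2α,19-bis(tert-butyldimethylsilyloxy)-6-oxo-12,13,14,15,16-pentanorlabd-7-en-11-oate, via 1,5-diketone Michael adduct 16 (not isolated), via β-hydroxy ketone aldol 17 (not isolated)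
Conditions: pyrrolidine (0.3 equiv), AcOH (0.3 equiv), toluene, 80 °C
Reagents that add atoms: none
Why: Pyrrolidinium acetate converts the C6 methyl ketone into its enamines; the C5=C6 enamine adds to C10, the β-carbon of the alkylidene acetoacetate (C5–C10), hydrolysis gives the 1,5-diketone 16, and the C7 enamine of 16 then attacks the C8 acetyl carbonyl (C7–C8) to give aldol 17, which dehydrates to the conjugated enone 18. The closest known reaction type is the Hagemann-ester (Knoevenagel-type) Michael–aldol condensation of a ketone with an alkylidene β-keto ester, here run intramolecularly. Ring A closes by a 6-(enolexo)-exo-trig conjugate addition through a chair transition state and ring B by a 6-(enolendo)-exo-trig aldol condensation. C10 and C5 are controlled by the C2 and C4 centres: in the favoured chair the C2 silyloxy group, the C5 acetyl group and the C10 dicarbonyl arm are equatorial and the C10 methyl is axial and anti to H5, whereas the other chair would place C2–OTBS, C4–CH3 and C10–CH3 all axial on one face; C5, α to the C6 ketone, can in addition equilibrate to the trans ring fusion, and C9 is formed as an inconsequential epimer mixture. The step needs regioselectivity of the Michael donor (C5, not C7) and of the aldol (C7 onto C8), which should be secured by ring size (six-membered against eight- and four-membered alternatives) and by the β-keto ester enolising towards C9, so that its methyl group (C17) is not nucleophilic.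

Step 10
Reactants: 18 methyl 2α,19-bis(tert-butyldimethylsilyloxy)-6-oxo-12,13,14,15,16-pentanorlabd-7-en-11-oate
Product: 20 2α,19-bis(tert-butyldimethylsilyloxy)-12,13,14,15,16-pentanorlabd-8-ene-6β,11-diol, via deconjugated keto ester 19 (not isolated)
Conditions: KN(SiMe3)2, THF, −78 °C; AcOH, −78 °C; then iBu2AlH, −78 → 0 °C
Reagents that add atoms: none
Why: γ-Deprotonation at C9 should give the extended enolate, kinetic protonation at its α-carbon C7 should move the alkene to C8=C9 (conjugated with the ester), and hydride reduction in the same flask should lock this position by turning the ester into the C11 alcohol and the ketone into the expected axial 6β-alcohol, whose configuration is corrected in steps 13 and 14.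

Step 11
Reactants: 20 2α,19-bis(tert-butyldimethylsilyloxy)-12,13,14,15,16-pentanorlabd-8-ene-6β,11-diol
Product: 21 11-bromo-2α,19-bis(tert-butyldimethylsilyloxy)-12,13,14,15,16-pentanorlabd-8-en-6β-ol
Conditions: NBS, Me2S, CH2Cl2, −20 → 0 °C
Reagents that add atoms: N-bromosuccinimide, O=C1CCC(=O)N1Br
Why: Corey–Kim bromination should convert the primary allylic alcohol into the bromide selectively, the hindered axial secondary C6 hydroxyl reacting much more slowly.

Step 12
Reactants: 21 11-bromo-2α,19-bis(tert-butyldimethylsilyloxy)-12,13,14,15,16-pentanorlabd-8-en-6β-ol; 22 3-(chloromethyl)furan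
Product: 24 15,16-epoxy-2α,19-bis(tert-butyldimethylsilyloxy)labda-8,13(16),14-trien-6β-ol, via (furan-3-ylmethyl)magnesium chloride 23 (not isolated)
Conditions: 22, Mg, THF, 0 °C; then 21, Li2CuCl4 (5 mol %), THF, −78 → 0 °C
Reagents that add atoms: none
Why: Copper-catalysed Grignard allylic substitution should couple the furylmethyl reagent at the primary carbon C11 (the γ-carbon C8 is fully substituted), forming C11–C12, with one further equivalent of 23 consumed by the free hydroxyl.

Step 13
Reactants: 24 15,16-epoxy-2α,19-bis(tert-butyldimethylsilyloxy)labda-8,13(16),14-trien-6β-ol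
Product: 25 15,16-epoxy-2α,19-bis(tert-butyldimethylsilyloxy)labda-8,13(16),14-trien-6-one
Conditions: Dess–Martin periodinane, NaHCO3, CH2Cl2, 0 °C
Reagents that add atoms: none
Why: Buffered Dess–Martin oxidation should give the β,γ-unsaturated C6 ketone without moving the tetrasubstituted alkene and without touching the furan.

Step 14
Reactants: 25 15,16-epoxy-2α,19-bis(tert-butyldimethylsilyloxy)labda-8,13(16),14-trien-6-one
Product: 26 15,16-epoxy-2α,19-bis(tert-butyldimethylsilyloxy)labda-8,13(16),14-trien-6α-ol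
Conditions: Li, NH3(l), THF, t-BuOH, −78 °C; then NH4Cl
Reagents that add atoms: none
Why: Dissolving-metal reduction of the ketone runs under thermodynamic control and should give the equatorial 6α-alcohol, whereas hydride reagents attack from the open α-face and return the axial 6β-alcohol; the furan, the isolated alkene and the silyl ethers should be inert.

Step 15
Reactants: 26 15,16-epoxy-2α,19-bis(tert-butyldimethylsilyloxy)labda-8,13(16),14-trien-6α-ol
Product: 27 6α-acetoxy-15,16-epoxy-2α,19-bis(tert-butyldimethylsilyloxy)labda-8,13(16),14-triene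
Conditions: Ac2O, DMAP, pyridine, rt
Reagents that add atoms: acetic anhydride, CC(=O)OC(C)=O
Why: DMAP-catalysed acylation should acetylate the only free hydroxyl.

Step 16
Reactants: 27 6α-acetoxy-15,16-epoxy-2α,19-bis(tert-butyldimethylsilyloxy)labda-8,13(16),14-triene
Product: 29 6α-acetoxy-2α,19-bis(tert-butyldimethylsilyloxy)labda-8,13-dien-15,16-olide, via 16-hydroxy butenolide 28 (not isolated)
Conditions: O2, hν, tetraphenylporphyrin (cat.), iPr2NEt, CH2Cl2, −78 °C; then NaBH4, MeOH, 0 °C; dilute HCl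
Reagents that add atoms: oxygen, O=O
Why: Singlet oxygen should add [4+2] to the electron-rich furan faster than it attacks the hindered tetrasubstituted alkene, the hindered amine should open the endoperoxide by removing the less hindered C15–H (Kornblum–DeLaMare-type) to place the carbonyl at C15, and NaBH4 reduction of the lactol with acid relactonisation should give the 15,16-olide.

Step 17
Reactants: 29 6α-acetoxy-2α,19-bis(tert-butyldimethylsilyloxy)labda-8,13-dien-15,16-olide
Product: 30 6α-acetoxy-2α,19-dihydroxylabda-8,13-dien-15,16-olide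
Conditions: HF·pyridine, THF, 0 °C → rt
Reagents that add atoms: none
Why: Buffered fluoride desilylation should free the C2 and C19 hydroxyls without acetate migration or opening of the butenolide.

Compound list
1 | (R)-epichlorohydrin | ClC[C@H]1CO1 | starting material
2 | isopropenylmagnesium bromide | CC(=C)[Mg]Br | starting material
3 | (R)-1-chloro-4-methylpent-4-en-2-ol | CC(=C)C[C@@H](O)CCl | intermediate
4 | (R)-2-(2-methylprop-2-en-1-yl)oxirane | CC(=C)C[C@@H]1CO1 | intermediate
5 | propionic acid | CCC(=O)O | starting material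
6 | (4S)-4-hydroxy-2,6-dimethylhept-6-enoic acid (C2 epimers) | CC(=C)C[C@@H](O)CC(C)C(=O)O | intermediate
7 | (5S)-3-methyl-5-(2-methylprop-2-en-1-yl)oxolan-2-one (C3 epimers, erased in step 3) | CC(=C)C[C@@H]1CC(C)C(=O)O1 | intermediate
8 | propargyl bromide | C#CCBr | starting material
9 | (3R,5R)-3-methyl-5-(2-methylprop-2-en-1-yl)-3-(prop-2-yn-1-yl)oxolan-2-one | CC(=C)C[C@@H]1C[C@](C)(C(=O)O1)CC#C | intermediate
10 | (2R,4R)-2,6-dimethyl-2-(prop-2-yn-1-yl)hept-6-ene-1,4-diol | CC(=C)C[C@@H](O)C[C@](C)(CO)CC#C | intermediate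
11 | (2R,4R)-1,4-bis(tert-butyldimethylsilyloxy)-2,6-dimethyl-2-(prop-2-yn-1-yl)hept-6-ene | CC(=C)C[C@@H](O[Si](C)(C)C(C)(C)C)C[C@](C)(CO[Si](C)(C)C(C)(C)C)CC#C | intermediate
12 | (4S,6R)-4-(tert-butyldimethylsilyloxy)-6-[(tert-butyldimethylsilyloxy)methyl]-6-methylnon-8-yn-2-one | CC(=O)C[C@@H](O[Si](C)(C)C(C)(C)C)C[C@](C)(CO[Si](C)(C)C(C)(C)C)CC#C | intermediate
13 | methyl acetoacetate | CC(=O)CC(=O)OC | starting material
14 | methyl (5R,7R)-2-acetyl-5-(tert-butyldimethylsilyloxy)-7-[(tert-butyldimethylsilyloxy)methyl]-3,7-dimethyldec-2-en-9-ynoate (E/Z mixture) | CC(=O)C(C(=O)OC)=C(C)C[C@@H](O[Si](C)(C)C(C)(C)C)C[C@](C)(CO[Si](C)(C)C(C)(C)C)CC#C | intermediate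
15 | methyl (5R,7S)-2-acetyl-5-(tert-butyldimethylsilyloxy)-7-[(tert-butyldimethylsilyloxy)methyl]-3,7-dimethyl-9-oxodec-2-enoate (E/Z mixture) | CC(=O)C(C(=O)OC)=C(C)C[C@@H](O[Si](C)(C)C(C)(C)C)C[C@](C)(CO[Si](C)(C)C(C)(C)C)CC(C)=O | intermediate
16 | 1,5-diketone Michael adduct: ring A closed, C5 acetyl and C10 CH(COCH3)CO2CH3 trans-diequatorial, C9 epimers | CC(=O)C(C(=O)OC)[C@@]1(C)C[C@@H](O[Si](C)(C)C(C)(C)C)C[C@](C)(CO[Si](C)(C)C(C)(C)C)[C@@H]1C(C)=O | intermediate
17 | β-hydroxy ketone aldol: methyl 2α,19-bis(tert-butyldimethylsilyloxy)-8-hydroxy-6-oxo-12,13,14,15,16-pentanorlabdan-11-oate (C8 and C9 epimers) | O=C1CC(C)(O)C(C(=O)OC)[C@@]2(C)C[C@@H](O[Si](C)(C)C(C)(C)C)C[C@](C)(CO[Si](C)(C)C(C)(C)C)[C@H]12 | intermediate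
18 | methyl 2α,19-bis(tert-butyldimethylsilyloxy)-6-oxo-12,13,14,15,16-pentanorlabd-7-en-11-oate (5α-H, 10β-CH3; 9α-H shown, C9 epimers converge) | O=C1C=C(C)[C@H](C(=O)OC)[C@@]2(C)C[C@@H](O[Si](C)(C)C(C)(C)C)C[C@](C)(CO[Si](C)(C)C(C)(C)C)[C@H]12 | intermediate
19 | methyl 2α,19-bis(tert-butyldimethylsilyloxy)-6-oxo-12,13,14,15,16-pentanorlabd-8-en-11-oate | O=C1CC(C)=C(C(=O)OC)[C@@]2(C)C[C@@H](O[Si](C)(C)C(C)(C)C)C[C@](C)(CO[Si](C)(C)C(C)(C)C)[C@H]12 | intermediate
20 | 2α,19-bis(tert-butyldimethylsilyloxy)-12,13,14,15,16-pentanorlabd-8-ene-6β,11-diol (6β shown as the expected epimer; C6 is reset in steps 13 and 14) | O[C@@H]1CC(C)=C(CO)[C@@]2(C)C[C@@H](O[Si](C)(C)C(C)(C)C)C[C@](C)(CO[Si](C)(C)C(C)(C)C)[C@H]12 | intermediate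
21 | 11-bromo-2α,19-bis(tert-butyldimethylsilyloxy)-12,13,14,15,16-pentanorlabd-8-en-6β-ol | O[C@@H]1CC(C)=C(CBr)[C@@]2(C)C[C@@H](O[Si](C)(C)C(C)(C)C)C[C@](C)(CO[Si](C)(C)C(C)(C)C)[C@H]12 | intermediate
22 | 3-(chloromethyl)furan | ClCc1ccoc1 | starting material
23 | (furan-3-ylmethyl)magnesium chloride | Cl[Mg]Cc1ccoc1 | intermediate
24 | 15,16-epoxy-2α,19-bis(tert-butyldimethylsilyloxy)labda-8,13(16),14-trien-6β-ol | O[C@@H]1CC(C)=C(CCc3ccoc3)[C@@]2(C)C[C@@H](O[Si](C)(C)C(C)(C)C)C[C@](C)(CO[Si](C)(C)C(C)(C)C)[C@H]12 | intermediate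
25 | 15,16-epoxy-2α,19-bis(tert-butyldimethylsilyloxy)labda-8,13(16),14-trien-6-one | O=C1CC(C)=C(CCc3ccoc3)[C@@]2(C)C[C@@H](O[Si](C)(C)C(C)(C)C)C[C@](C)(CO[Si](C)(C)C(C)(C)C)[C@H]12 | intermediate
26 | 15,16-epoxy-2α,19-bis(tert-butyldimethylsilyloxy)labda-8,13(16),14-trien-6α-ol | O[C@H]1CC(C)=C(CCc3ccoc3)[C@@]2(C)C[C@@H](O[Si](C)(C)C(C)(C)C)C[C@](C)(CO[Si](C)(C)C(C)(C)C)[C@H]12 | intermediate
27 | 6α-acetoxy-15,16-epoxy-2α,19-bis(tert-butyldimethylsilyloxy)labda-8,13(16),14-triene | CC(=O)O[C@H]1CC(C)=C(CCc3ccoc3)[C@@]2(C)C[C@@H](O[Si](C)(C)C(C)(C)C)C[C@](C)(CO[Si](C)(C)C(C)(C)C)[C@H]12 | intermediate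
28 | 6α-acetoxy-16-hydroxy-2α,19-bis(tert-butyldimethylsilyloxy)labda-8,13-dien-15,16-olide (C16 epimers) | CC(=O)O[C@H]1CC(C)=C(CCC3=CC(=O)OC3O)[C@@]2(C)C[C@@H](O[Si](C)(C)C(C)(C)C)C[C@](C)(CO[Si](C)(C)C(C)(C)C)[C@H]12 | intermediate
29 | 6α-acetoxy-2α,19-bis(tert-butyldimethylsilyloxy)labda-8,13-dien-15,16-olide | CC(=O)O[C@H]1CC(C)=C(CCC3=CC(=O)OC3)[C@@]2(C)C[C@@H](O[Si](C)(C)C(C)(C)C)C[C@](C)(CO[Si](C)(C)C(C)(C)C)[C@H]12 | intermediate
30 | 6α-acetoxy-2α,19-dihydroxylabda-8,13-dien-15,16-olide (CNP0231903.1) | CC(=O)O[C@H]1CC(C)=C(CCC2=CC(=O)OC2)[C@@]2(C)C[C@@H](O)C[C@](C)(CO)[C@H]12 | target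

Total step count: 17 steps.
Longest linear sequence: 17 steps (1 → 30); compounds 2, 5, 8, 13 and 22 are commercial and enter directly.

Steps most likely to fail

Step 9 (key step). The conjugate addition at the fully substituted C10 may be too slow or too reversible, so that deconjugation or retro-Knoevenagel cleavage of the acceptor outruns ring closure. The fallback sets out from 12 and comes back to the route at 18. Knoevenagel condensation of 12 with dimethyl malonate (TiCl4, pyridine) would give the alkylidene malonate F1, and gold-catalysed hydration of its alkyne would give the keto alkylidene malonate F2. NaOMe in MeOH would then drive a Michael–Dieckmann annulation, with the 1,3-dione enolate as thermodynamic sink, to the bicyclic 1,3-dione ester F3. O-Triflation at the less hindered C8 oxygen (PhNTf2, iPr2NEt) would give the vinylogous triflate F4, and Me2CuLi would replace the triflate by methyl to give 18. This costs two more steps but rests on the classical dione annulation.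

Step 7. Condensation at a methyl ketone that carries a β-silyloxy group may stall, or β-elimination of the silyloxy group may compete under TiCl4/pyridine. The fallback sets out from 12 and comes back at 14. Mukaiyama aldol addition of methyl 3-(trimethylsilyloxy)but-2-enoate to 12 (TiCl4, CH2Cl2, −78 °C) would give the tertiary aldol F5, which the Burgess reagent would dehydrate to 14.

Step 10. Protonation of the extended enolate at C9 instead of C7, or reconjugation of 19 before it is reduced, would return the C7=C8 isomer. The fallback sets out from 18 and comes back at 20. Luche reduction (NaBH4, CeCl3·7H2O, MeOH) would give the allylic alcohol F6. DBU would then move the alkene, no longer held by a ketone, into conjugation with the ester to give the conjugated hydroxy ester F7, and iBu2AlH would reduce F7 to 20.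

Further compounds
F1 | step 9 | dimethyl alkylidene malonate (analogue of 14 with CO2CH3 in place of acetyl) | COC(=O)C(C(=O)OC)=C(C)C[C@@H](O[Si](C)(C)C(C)(C)C)C[C@](C)(CO[Si](C)(C)C(C)(C)C)CC#C
F2 | step 9 | keto alkylidene malonate (analogue of 15 with CO2CH3 in place of acetyl) | COC(=O)C(C(=O)OC)=C(C)C[C@@H](O[Si](C)(C)C(C)(C)C)C[C@](C)(CO[Si](C)(C)C(C)(C)C)CC(C)=O
F3 | step 9 | methyl 2α,19-bis(tert-butyldimethylsilyloxy)-6,8-dioxo-12,13,14,15,16,17-hexanorlabdan-11-oate (bicyclic 1,3-dione ester, enol tautomers, C9 epimers) | O=C1CC(=O)C(C(=O)OC)[C@@]2(C)C[C@@H](O[Si](C)(C)C(C)(C)C)C[C@](C)(CO[Si](C)(C)C(C)(C)C)[C@H]12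
F4 | step 9 | vinylogous triflate: methyl 2α,19-bis(tert-butyldimethylsilyloxy)-6-oxo-8-(trifluoromethylsulfonyloxy)-12,13,14,15,16,17-hexanorlabd-7-en-11-oate | O=C1C=C(OS(=O)(=O)C(F)(F)F)C(C(=O)OC)[C@@]2(C)C[C@@H](O[Si](C)(C)C(C)(C)C)C[C@](C)(CO[Si](C)(C)C(C)(C)C)[C@H]12
F5 | step 7 | tertiary aldol: methyl 2-acetyl-5-(tert-butyldimethylsilyloxy)-7-[(tert-butyldimethylsilyloxy)methyl]-3-hydroxy-3,7-dimethyldec-9-ynoate (C2 and C3 epimers) | CC(=O)C(C(=O)OC)C(C)(O)C[C@@H](O[Si](C)(C)C(C)(C)C)C[C@](C)(CO[Si](C)(C)C(C)(C)C)CC#C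
F6 | step 10 | allylic alcohol: methyl 2α,19-bis(tert-butyldimethylsilyloxy)-6β-hydroxy-12,13,14,15,16-pentanorlabd-7-en-11-oate | O[C@@H]1C=C(C)[C@H](C(=O)OC)[C@@]2(C)C[C@@H](O[Si](C)(C)C(C)(C)C)C[C@](C)(CO[Si](C)(C)C(C)(C)C)[C@H]12
F7 | step 10 | conjugated hydroxy ester: methyl 2α,19-bis(tert-butyldimethylsilyloxy)-6β-hydroxy-12,13,14,15,16-pentanorlabd-8-en-11-oate | O[C@@H]1CC(C)=C(C(=O)OC)[C@@]2(C)C[C@@H](O[Si](C)(C)C(C)(C)C)C[C@](C)(CO[Si](C)(C)C(C)(C)C)[C@H]12
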